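The readings are simulated on assumed constants; the scatter is artificial.

Late in a run target climbs on a nearly straight line, after a lag (the pre-steady-state phase), and I reckon with that late slope alone.

the same everywhere: substrate 1.5 M; gas 170 mM (held)
- delta: free catalyst 150 mM; added ligand 80 mM; temperature −18 °C; run made earlier
- zeta: free catalyst 150 mM; added ligand 180 mM; temperature 10 °C; run made earlier
- eta: free catalyst 75 mM; added ligand 120 mM; temperature −18 °C; run made earlier
- winter: free catalyst 150 mM; added ligand 120 mM; temperature −30 °C; time 3.0 min
- autumn: free catalyst 150 mM; added ligand 120 mM; temperature −5 °C; time 3.0 min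
- dusk: free catalyst 150 mM; added ligand 120 mM; temperature 20 °C; time 3.0 min

- delta (time / s: target / %, substrate / %): 10.0: 0, 95.7; 15.0: 0.3, 94.1; 30.0: 0, 94.0; 50.0: 0.6, 91.2; 60.0: 0.9, 91.1; 90.0: 2.2, 90.2; 120: 3.9, 88.6
- zeta (time / s: target / %, substrate / %): 10.0: 3.3, 93.3; 12.0: 5.2, 92.3; 20.0: 9.7, 87.5; 30.0: 15.2, 82.5
- eta (time / s: target / %, substrate / %): 20.0: 0.9, 97.4; 40.0: 0, 97.8; 60.0: 0, 96.2; 90.0: 0.9, 95.3; 120: 1.8, 95.0

(readings scatter by 0.5 percentage points)

- the flask that comes out highest in amount of target, in percent of the substrate charged, or "all alike" when all lie within 1.5 percentage points (winter / autumn / dusk / all alike)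
- target at the end, in percent of the substrate charged, winter
- target at the end, in percent of the substrate charged, autumn
- target at the end, in percent of the substrate charged, dusk

- at the start none of the gas is in solution

The last two target readings of delta give 29.4 min for the whole charge, and those of zeta give 3.03 min. I call this time the clearing time.

Autumn lies 0.464 of the way from delta to zeta in temperature and 0.400 of the way in added ligand, so I interpolate logarithmically. This gives autumn's clearing time 10.2 min.

Two things slow autumn. The lag, read where the late lines reach zero, is 51.2 s in delta and 2.36 s in zeta, hence 12.3 s in autumn, which costs a factor 0.932 and leaves 27.3% as the first answer.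

I then assume the rate follows substrate. The slopes were read near 85.5% substrate, and the missing material averages 4.90%. Putting the first answer back gives a factor 0.952, and a second round gives 26.2% for autumn.

Extrapolated, dusk clears in 1.35 min, shorter than its run, so I expect dusk highest. Winter's lag extrapolates to 3.19 min, longer than its run, so I expect hardly any target there.

The forecast, reading that “binding weakens on warming”, names dusk, with 0.8%, 30% and 93% for winter, autumn and dusk, its autumn standing above mine.

The flasks give 0.521%, 27.8% and 99.2%, with dusk highest.

    substrate + free catalyst ⇌ catalyst intermediate A (K = 0.890 M⁻¹, k = 1.20 M⁻¹ s⁻¹, Ea = 46.0 kJ mol⁻¹, ΔH = −52.0 kJ mol⁻¹)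
    partner + catalyst intermediate A → catalyst intermediate B (k = 8.90 M⁻¹ s⁻¹, Ea = 49.0 kJ mol⁻¹)
    catalyst intermediate B → free catalyst + target (k = 0.680 s⁻¹, Ea = 79.0 kJ mol⁻¹)
    free catalyst + added ligand ⇌ idle complex (K = 70.0 M⁻¹, k = 45.0 M⁻¹ s⁻¹, Ea = 42.0 kJ mol⁻¹, ΔH = −2.00 kJ mol⁻¹)
    gas ⇌ partner, rate k5*(csat - [partner]) (kL = 26.0 s⁻¹)
    (constants at 20 °C)

Autumn's target goes from 13.4% at 1.50 min to 27.8% at 3.00 min, a clearing time of 10.4 min against my 10.2 min. In winter, substrate takes free catalyst at 0.24 of the forward rate at which added ligand takes it at the start, and at 0.37 of that rate at the asked time. There the idle complex holds 31.6% of the catalyst charged, and target stands at 0.521%.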